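**Plan**

1. Retrosynthesis: first the three O–Si bonds are cut, then the ring O–C(spiro) bond of the six-membered ring (giving hydroxy dihydrofuran 21), then, together, the C(spiro)–CH2 bond and the CH(CH3)–CH(O) bond of the six-membered ring.
2. Enabling feature: in the six-membered ring the sequence O–CH(side chain)–CH(CH3)–CH2–CH2–C(spiro) is a crotyl unit (methyl carbon, methine and two CH2) set between an aldehyde-level carbon (the ring CH–O) and a carboxyl-level carbon (the spiro ketal carbon, which together with the five-membered ring is a γ-lactone).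
3. Forward: aldehyde 7 (5 steps) and lactone-derived ketene acetal phosphate 17 (5 steps, five-membered ring carried in as the γ-lactone) are joined through (E)-crotylboronate 18 in one flask by crotylboration, hydroboration and B-alkyl Suzuki–Miyaura coupling. Acid then closes the six-membered ring and fluoride frees the triol.
4. Stereochemistry: the side-chain carbinol next to the six-membered ring comes from (R)-glycidyl ether 2 and the Z-alkene from Lindlar semihydrogenation. The ring CH–O and CH–CH3 centres come from the chair crotylboration (catalyst-controlled face, anti from the E-crotyl geometry).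
5. The west carbinol comes from a catalytic Mukaiyama aldol, the five-membered-ring CH–O centre from 1,3-anti hydride delivery, and the spiro centre from anomeric (thermodynamic) control.

Key step: step 11

Remark: 2 and 9 are taken as purchasable; otherwise each is one routine operation from (S)-glycidol (PMB etherification) or S-ethyl thioacetate (LDA, Me3SiCl).
Abbreviations: TBS = tert-butyldimethylsilyl, PMB = 4-methoxybenzyl, TES = triethylsilyl, pin = pinacolato, 9-BBN = 9-borabicyclo[3.3.1]nonane, TRIP = 3,3'-bis(2,4,6-triisopropylphenyl)-1,1'-binaphthyl-2,2'-diyl hydrogen phosphate, CSA = camphorsulfonic acid.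

**Route**

Step 1
Reactants: 1 tert-butyl(but-3-yn-1-yloxy)dimethylsilane; 2 (R)-2-{[(4-methoxybenzyl)oxy]methyl}oxirane
Product: 3 (R)-7-(TBS-oxy)-1-(PMB-oxy)hept-4-yn-2-ol
Conditions: n-BuLi, THF, −78 °C; BF3·OEt2; then 2, −78 °C; aq NH4Cl
Reagents that add atoms: none
Why: The lithium acetylide, activated by BF3, opens the terminal epoxide at its CH2 carbon (Lewis acid-promoted epoxide alkynylation), so the stereocentre of 2 is carried over untouched.

Step 2
Reactants: 3 (R)-7-(TBS-oxy)-1-(PMB-oxy)hept-4-yn-2-ol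
Product: 4 (R,Z)-7-(TBS-oxy)-1-(PMB-oxy)hept-4-en-2-ol
Conditions: H2 (1 atm), Pd/CaCO3 poisoned with Pb(OAc)2, quinoline, EtOAc, rt
Reagents that add atoms: none
Why: Lindlar semihydrogenation adds H2 syn to the alkyne on the poisoned palladium surface and should stop at the Z-alkene, leaving the PMB ether intact.

Step 3
Reactants: 4 (R,Z)-7-(TBS-oxy)-1-(PMB-oxy)hept-4-en-2-ol
Product: 5 1-({[(2R,4Z)-2,7-bis(TBS-oxy)hept-4-en-1-yl]oxy}methyl)-4-methoxybenzene
Conditions: TBSCl, imidazole, DMF, rt
Reagents that add atoms: tert-butyldimethylsilyl chloride, C[Si](C)(Cl)C(C)(C)C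
Why: Imidazole-assisted silylation of the secondary alcohol installs a group that should survive every later step until fluoride.

Step 4
Reactants: 5 1-({[(2R,4Z)-2,7-bis(TBS-oxy)hept-4-en-1-yl]oxy}methyl)-4-methoxybenzene
Product: 6 (R,Z)-2,7-bis(TBS-oxy)hept-4-en-1-ol
Conditions: DDQ, CH2Cl2/pH 7 phosphate buffer, 0 °C
Reagents that add atoms: none
Why: Oxidative PMB cleavage (hydride abstraction by DDQ, hydrolysis of the oxocarbenium ion) frees only the primary alcohol, the silyl ethers and the isolated Z-alkene being inert.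

Step 5
Reactants: 6 (R,Z)-2,7-bis(TBS-oxy)hept-4-en-1-ol
Product: 7 (R,Z)-2,7-bis(TBS-oxy)hept-4-enal
Conditions: Dess–Martin periodinane, CH2Cl2, 0 °C → rt; used at once
Reagents that add atoms: none
Why: Dess–Martin oxidation under non-basic conditions should give the α-silyloxy aldehyde without epimerisation of the adjacent centre.

Step 6
Reactants: 8 hex-5-enal; 9 [1-(ethylsulfanyl)ethenyl]oxy(trimethyl)silane
Product: 11 S-ethyl (S)-3-hydroxyoct-7-enethioate, via trimethylsilyl ether 10 (not isolated)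
Conditions: (R)-BINOL (20 mol%), Ti(OiPr)4 (20 mol%), 4 Å MS, Et2O, −20 °C; then 1 M HCl, THF
Reagents that add atoms: none
Why: Titanium–BINOL-catalysed Mukaiyama aldol addition in which the chiral Lewis acid binds the aldehyde and exposes its Re face to the silyl ketene thioacetal, setting the carbinol centre (S) under catalyst control.

Step 7
Reactants: 11 S-ethyl (S)-3-hydroxyoct-7-enethioate; 12 (3-ethoxy-3-oxopropyl)zinc bromide
Product: 13 ethyl (S)-6-hydroxy-4-oxoundec-10-enoate
Conditions: PdCl2(PPh3)2 (5 mol%), excess 12, THF/toluene, rt; 1 M HCl work-up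
Reagents that add atoms: none
Why: Fukuyama coupling, in which zerovalent palladium inserts into the C–S bond of the thioester and the mild alkylzinc transfers the ester-bearing ethyl group, should give the ketone without touching hydroxyl, ester or alkene.

Step 8
Reactants: 13 ethyl (S)-6-hydroxy-4-oxoundec-10-enoate
Product: 15 (S)-5-[(S)-2-hydroxyhept-6-en-1-yl]dihydrofuran-2(3H)-one, via anti-diol ester 14 (not isolated)
Conditions: Me4NBH(OAc)3, MeCN/AcOH (1:1), −30 °C; then TsOH·H2O (cat.), CH2Cl2, rt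
Reagents that add atoms: none
Why: Evans–Saksena reduction, in which the β-hydroxyl binds boron and delivers hydride intramolecularly through a chair transition state, sets the new carbinol centre 1,3-anti (S), and the γ-hydroxy ester then lactonises under acid.

Step 9
Reactants: 15 (S)-5-[(S)-2-hydroxyhept-6-en-1-yl]dihydrofuran-2(3H)-one
Product: 16 (S)-5-[(S)-2-(TBS-oxy)hept-6-en-1-yl]dihydrofuran-2(3H)-one
Conditions: TBSCl, imidazole, DMF, rt
Reagents that add atoms: tert-butyldimethylsilyl chloride, C[Si](C)(Cl)C(C)(C)C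
Why: Standard silylation masks the only free hydroxyl before the strongly basic enolisation.

Step 10
Reactants: 16 (S)-5-[(S)-2-(TBS-oxy)hept-6-en-1-yl]dihydrofuran-2(3H)-one
Product: 17 (S)-5-[(S)-2-(TBS-oxy)hept-6-en-1-yl]-4,5-dihydrofuran-2-yl diphenyl phosphate
Conditions: KN(SiMe3)2, (PhO)2P(O)Cl, HMPA, THF, −78 °C; filtered through Et3N-deactivated silica and used at once
Reagents that add atoms: diphenyl chlorophosphate, O=P(Cl)(Oc1ccccc1)Oc1ccccc1
Why: O-phosphorylation of the potassium lactone enolate gives the cyclic ketene acetal phosphate that serves as the carboxyl-level electrophile, the remote stereocentres being unaffected.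

Step 11
Reactants: 7 (R,Z)-2,7-bis(TBS-oxy)hept-4-enal; 18 2-[(2E)-but-2-en-1-yl]-4,4,5,5-tetramethyl-1,3,2-dioxaborolane; 17 (S)-5-[(S)-2-(TBS-oxy)hept-6-en-1-yl]-4,5-dihydrofuran-2-yl diphenyl phosphate
Product: 21 (3R,4R,5R,7Z)-5,10-bis(TBS-oxy)-1-{(5S)-5-[(2S)-2-(TBS-oxy)hept-6-en-1-yl]-4,5-dihydrofuran-2-yl}-3-methyldec-7-en-4-ol, via pinacol borate 19 (not isolated), via B-alkyl-9-BBN 20 (not isolated)
Conditions: 7, 18 (slight excess), (R)-TRIP (5 mol%), 4 Å MS, toluene, −30 °C; then 9-BBN dimer, THF, rt; then 3 M aq Cs2CO3, then 17, PdCl2(dppf) (10 mol%), DMF, rt → 50 °C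
Reagents that add atoms: none
Why: The phosphoric acid activates the boronate by hydrogen bonding and the E-crotyl group is delivered to the aldehyde through a closed chair transition state, making the CH(O)–CH(CH3) bond; 9-BBN then adds anti-Markovnikov to the new vinyl group, and the primary alkylborane, as its hydroxyborate, transmetalates to the divalent palladium species formed by oxidative addition of zerovalent palladium into the C–O(phosphate) bond of 17, reductive elimination making the CH2–C(enol ether) bond. The closest known reaction types are the chiral phosphoric acid-catalysed crotylboration of aldehydes and the B-alkyl Suzuki–Miyaura coupling of lactone-derived ketene acetal phosphates, here run consecutively in one flask. No ring is closed in this step: the five-membered ring comes in with the lactone-derived partner, and the six-membered ring closes in step 12 by 6-exo-trig addition of the new hydroxyl to the protonated enol ether. The new carbinol centre is set by the catalyst: (R)-TRIP is expected to direct attack to the Re face, which gives the syn relation to the silyloxy-bearing carbon against the modest Felkin/Cornforth bias of the substrate, and the methyl-bearing centre follows from the E geometry of the crotyl unit in the chair (anti). The step needs catalyst-over-substrate facial control, hydroboration of the monosubstituted vinyl group only (secured by the strong preference of 9-BBN for terminal over Z-disubstituted alkenes), and protection of the terminal alkene of 17 from B–H (secured by destroying residual 9-BBN with the aqueous base before 17 is added).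

Step 12
Reactants: 21 (3R,4R,5R,7Z)-5,10-bis(TBS-oxy)-1-{(5S)-5-[(2S)-2-(TBS-oxy)hept-6-en-1-yl]-4,5-dihydrofuran-2-yl}-3-methyldec-7-en-4-ol
Product: 22 tris-TBS ether of attenol A, (2S,5S,7R,8R)-7-[(1R,3Z)-1,6-bis(TBS-oxy)hex-3-en-1-yl]-2-[(2S)-2-(TBS-oxy)hept-6-en-1-yl]-8-methyl-1,6-dioxaspiro[4.5]decane
Conditions: CSA (10 mol%), CH2Cl2, 0 °C → rt
Reagents that add atoms: none
Why: Protonation of the enol ether gives a cyclic oxocarbenium ion that the δ-hydroxyl traps (6-exo-trig), and acid equilibration should lead to the spiro epimer with the five-membered-ring oxygen axial on a chair six-membered ring carrying both carbon substituents equatorial (anomeric control), while the silyl group on the neighbouring oxygen excludes the bicyclic ketal isomer.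

Step 13
Reactants: 22 tris-TBS ether of attenol A
Product: 23 attenol A, (1R,3Z)-1-{(2S,5S,7R,8R)-2-[(2S)-2-hydroxyhept-6-en-1-yl]-8-methyl-1,6-dioxaspiro[4.5]decan-7-yl}hex-3-ene-1,6-diol
Conditions: n-Bu4NF, THF, rt → 40 °C
Reagents that add atoms: none
Why: Fluoride cleaves the three Si–O bonds under non-acidic conditions, so the ketal configuration set in step 12 should be retained.

**Compound list**

1 | tert-butyl(but-3-yn-1-yloxy)dimethylsilane | C#CCCO[Si](C)(C)C(C)(C)C | starting material
2 | (R)-2-{[(4-methoxybenzyl)oxy]methyl}oxirane | COc1ccc(COC[C@H]2CO2)cc1 | starting material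
3 | (R)-7-(TBS-oxy)-1-(PMB-oxy)hept-4-yn-2-ol | COc1ccc(COC[C@H](O)CC#CCCO[Si](C)(C)C(C)(C)C)cc1 | intermediate
4 | (R,Z)-7-(TBS-oxy)-1-(PMB-oxy)hept-4-en-2-ol | COc1ccc(COC[C@H](O)C/C=C\CCO[Si](C)(C)C(C)(C)C)cc1 | intermediate
5 | 1-({[(2R,4Z)-2,7-bis(TBS-oxy)hept-4-en-1-yl]oxy}methyl)-4-methoxybenzene | COc1ccc(COC[C@H](O[Si](C)(C)C(C)(C)C)C/C=C\CCO[Si](C)(C)C(C)(C)C)cc1 | intermediate
6 | (R,Z)-2,7-bis(TBS-oxy)hept-4-en-1-ol | OC[C@H](O[Si](C)(C)C(C)(C)C)C/C=C\CCO[Si](C)(C)C(C)(C)C | intermediate
7 | (R,Z)-2,7-bis(TBS-oxy)hept-4-enal | O=C[C@H](O[Si](C)(C)C(C)(C)C)C/C=C\CCO[Si](C)(C)C(C)(C)C | intermediate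
8 | hex-5-enal | C=CCCCC=O | starting material
9 | [1-(ethylsulfanyl)ethenyl]oxy(trimethyl)silane | C=C(SCC)O[Si](C)(C)C | starting material
10 | S-ethyl (S)-3-(trimethylsilyloxy)oct-7-enethioate | C=CCCC[C@H](O[Si](C)(C)C)CC(=O)SCC | intermediate
11 | S-ethyl (S)-3-hydroxyoct-7-enethioate | C=CCCC[C@H](O)CC(=O)SCC | intermediate
12 | (3-ethoxy-3-oxopropyl)zinc bromide | CCOC(=O)CC[Zn]Br | starting material
13 | ethyl (S)-6-hydroxy-4-oxoundec-10-enoate | C=CCCC[C@H](O)CC(=O)CCC(=O)OCC | intermediate
14 | ethyl (4S,6S)-4,6-dihydroxyundec-10-enoate | C=CCCC[C@H](O)C[C@@H](O)CCC(=O)OCC | intermediate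
15 | (S)-5-[(S)-2-hydroxyhept-6-en-1-yl]dihydrofuran-2(3H)-one | C=CCCC[C@H](O)C[C@@H]1CCC(=O)O1 | intermediate
16 | (S)-5-[(S)-2-(TBS-oxy)hept-6-en-1-yl]dihydrofuran-2(3H)-one | C=CCCC[C@H](O[Si](C)(C)C(C)(C)C)C[C@@H]1CCC(=O)O1 | intermediate
17 | (S)-5-[(S)-2-(TBS-oxy)hept-6-en-1-yl]-4,5-dihydrofuran-2-yl diphenyl phosphate | C=CCCC[C@H](O[Si](C)(C)C(C)(C)C)C[C@@H]1CC=C(OP(=O)(Oc2ccccc2)Oc2ccccc2)O1 | intermediate
18 | 2-[(2E)-but-2-en-1-yl]-4,4,5,5-tetramethyl-1,3,2-dioxaborolane | C/C=C/CB1OC(C)(C)C(C)(C)O1 | starting material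
19 | 2-{[(3R,4R,5R,7Z)-5,10-bis(TBS-oxy)-3-methyldeca-1,7-dien-4-yl]oxy}-4,4,5,5-tetramethyl-1,3,2-dioxaborolane | C=C[C@@H](C)[C@@H](OB1OC(C)(C)C(C)(C)O1)[C@H](O[Si](C)(C)C(C)(C)C)C/C=C\CCO[Si](C)(C)C(C)(C)C | intermediate
20 | 9-{(3R,4R,5R,7Z)-5,10-bis(TBS-oxy)-3-methyl-4-[(pin)B-oxy]dec-7-en-1-yl}-9-borabicyclo[3.3.1]nonane | C(B1C2CCCC1CCC2)C[C@@H](C)[C@@H](OB3OC(C)(C)C(C)(C)O3)[C@H](O[Si](C)(C)C(C)(C)C)C/C=C\CCO[Si](C)(C)C(C)(C)C | intermediate
21 | (3R,4R,5R,7Z)-5,10-bis(TBS-oxy)-1-{(5S)-5-[(2S)-2-(TBS-oxy)hept-6-en-1-yl]-4,5-dihydrofuran-2-yl}-3-methyldec-7-en-4-ol | C=CCCC[C@H](O[Si](C)(C)C(C)(C)C)C[C@@H]1CC=C(CC[C@@H](C)[C@@H](O)[C@H](O[Si](C)(C)C(C)(C)C)C/C=C\CCO[Si](C)(C)C(C)(C)C)O1 | intermediate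
22 | (2S,5S,7R,8R)-7-[(1R,3Z)-1,6-bis(TBS-oxy)hex-3-en-1-yl]-2-[(2S)-2-(TBS-oxy)hept-6-en-1-yl]-8-methyl-1,6-dioxaspiro[4.5]decane | C=CCCC[C@H](O[Si](C)(C)C(C)(C)C)C[C@@H]1CC[C@@]2(CC[C@@H](C)[C@H]([C@H](O[Si](C)(C)C(C)(C)C)C/C=C\CCO[Si](C)(C)C(C)(C)C)O2)O1 | intermediate
23 | attenol A, (1R,3Z)-1-{(2S,5S,7R,8R)-2-[(2S)-2-hydroxyhept-6-en-1-yl]-8-methyl-1,6-dioxaspiro[4.5]decan-7-yl}hex-3-ene-1,6-diol | C=CCCC[C@H](O)C[C@@H]1CC[C@@]2(CC[C@@H](C)[C@H]([C@H](O)C/C=C\CCO)O2)O1 | target

**Step count and risks**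

Total step count: 13. Longest linear sequence: 8 steps (steps 1–5 or 6–10, then 11–13).

Steps most likely to fail:

Step 11. Facial selectivity may erode because catalyst control opposes the Felkin/Cornforth preference of the α-silyloxy aldehyde, and the three telescoped stages may interfere with one another. The fallback sets out from 7 and replaces catalyst control by a stoichiometric chiral reagent with the stages run separately. Aldehyde 7 is treated with (E)-crotyldiisopinocampheylborane (from trans-2-butene, KOtBu, n-BuLi, (+)-Ipc2BOMe and BF3·OEt2; THF, −78 °C; NaOH/H2O2 work-up), the antipode expected to attack the Re face. This should give (3R,4R,5R,7Z)-5,10-bis(TBS-oxy)-3-methyldeca-1,7-dien-4-ol F1, which is purified to a single diastereomer. F1 is then hydroborated with 9-BBN and coupled with 17 under the palladium conditions of step 11 as a separate operation, and the route is rejoined at 21.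

Step 10. O-phosphorylation may compete with C-phosphorylation, and the five-membered ketene acetal phosphate may be lost by hydrolysis or thermal decomposition before or during the coupling. The fallback sets out from 16 and uses an acyl electrophile in place of the ketene acetal phosphate. Lactone 16 is opened with Me3Al/EtSH to S-ethyl (4S,6S)-6-(TBS-oxy)-4-hydroxyundec-10-enethioate F2, which is silylated at once (Et3SiOTf, 2,6-lutidine) to S-ethyl (4S,6S)-6-(TBS-oxy)-4-(TES-oxy)undec-10-enethioate F3. In the flask of step 11, alkylborane 20 is then coupled with F3 by a Liebeskind–Srogl ketone synthesis (Pd2(dba)3, tri(2-furyl)phosphine, copper thiophene-2-carboxylate Cu(O2CC4H3S), Cs2CO3, THF). This should give (3Z,6R,7R,8R,14S,16S)-1,6,16-tris(TBS-oxy)-7-hydroxy-8-methyl-14-(TES-oxy)henicosa-3,20-dien-11-one F4. Pyridinium p-toluenesulfonate in MeOH at 0 °C then removes the TES group and closes both ketal rings, and the route is rejoined at 22.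

Step 6. Enantioface discrimination in the titanium–BINOL aldol may be insufficient with an unbranched aliphatic aldehyde. The fallback sets out from 8 and sets the carbinol centre by ketone hydrogenation instead of aldol addition. Aldehyde 8 is homologated by the Roskamp reaction (ethyl diazoacetate, SnCl2 cat., CH2Cl2) to ethyl 3-oxooct-7-enoate F5. Noyori hydrogenation (RuCl2[(S)-BINAP], H2 at low pressure to spare the terminal alkene, EtOH, 50 °C) should give ethyl (S)-3-hydroxyoct-7-enoate F6. Me3Al/EtSH converts the ester into the thioester, and the route is rejoined at 11.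

Further compounds
F1 | step 11 | (3R,4R,5R,7Z)-5,10-bis(TBS-oxy)-3-methyldeca-1,7-dien-4-ol | C=C[C@@H](C)[C@@H](O)[C@H](O[Si](C)(C)C(C)(C)C)C/C=C\CCO[Si](C)(C)C(C)(C)C
F2 | step 10 | S-ethyl (4S,6S)-6-(TBS-oxy)-4-hydroxyundec-10-enethioate | C=CCCC[C@H](O[Si](C)(C)C(C)(C)C)C[C@@H](O)CCC(=O)SCC
F3 | step 10 | S-ethyl (4S,6S)-6-(TBS-oxy)-4-(TES-oxy)undec-10-enethioate | C=CCCC[C@H](O[Si](C)(C)C(C)(C)C)C[C@@H](O[Si](CC)(CC)CC)CCC(=O)SCC
F4 | step 10 | (3Z,6R,7R,8R,14S,16S)-1,6,16-tris(TBS-oxy)-7-hydroxy-8-methyl-14-(TES-oxy)henicosa-3,20-dien-11-one | C=CCCC[C@H](O[Si](C)(C)C(C)(C)C)C[C@@H](O[Si](CC)(CC)CC)CCC(=O)CC[C@@H](C)[C@@H](O)[C@H](O[Si](C)(C)C(C)(C)C)C/C=C\CCO[Si](C)(C)C(C)(C)C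
F5 | step 6 | ethyl 3-oxooct-7-enoate | C=CCCCC(=O)CC(=O)OCC
F6 | step 6 | ethyl (S)-3-hydroxyoct-7-enoate | C=CCCC[C@H](O)CC(=O)OCC
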